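**Retrosynthetic overview**
1. Structural feature used: in ring A the neighbouring carbons C4a and C8a carry the C4 carbon and the C1 carboxyl carbon, and the C8 oxygen sits next to C8a. An aryne spanning C4a–C8a is therefore polarised so that a carbon nucleophile enters at C4a and an acyl group ends on C8a.
2. Key disconnection: C4–C4a and C8a–C1 are cut together, giving an o-silylaryl triflate of ring A and diallyl methylmalonate (aryne insertion into a C–C(=O) sigma bond).
3. Late disconnections: O2–C3 (lactol to keto acid), the CH2–O bond of the side arm (diazoketone plus ring B acid, O–H insertion), and C3–CH2 (acid chloride plus diazomethane). C4 is fixed by ketene deracemisation with (S)-pantolactone, and C3 then follows C4 by ring–chain equilibration.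
4. Ring order: rings A and B are bought as arenes. The lactol ring (C1, O2, C3, C4, C4a, C8a) is the only ring built, and it closes in the penultimate step.

Key step: step 6

Numbering used throughout (isochroman-1-one): C1 lactone carbonyl, O2, C3 lactol carbon, C4 (CH–CH3), C4a, C5 (CH3), C6 (OCH3), C7 (H), C8 (OH), C8a. Ring A is this arene. Ring B is the trimethylresorcylate arene (C1 carboxyl, C2 OH, C3 CH3, C4 OH, C5 CH3, C6 CH3). The target is (3R,4S).

Assumption: C3 is a lactol carbon that equilibrates through the open keto acid. The drawn (3R) epimer has C3–OH axial (anomeric effect) and anti to the pseudoaxial C4 methyl group (which thereby avoids the C5 methyl group), with the acyloxymethyl arm equatorial, and it is taken to be the equilibrium form.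

**Step 1**
Reactants: 1 2-hydroxy-4,6-dimethoxybenzaldehyde
Product: 2 3,5-dimethoxy-2-methylphenol
Conditions: H2 (3 bar), 10% Pd/C, AcOH, rt
Reagents that add atoms: none
Why: Catalytic hydrogenolysis of an aryl aldehyde to the methylarene is easy here because the ortho hydroxy group and the two methoxy groups stabilise positive charge at the benzylic carbon, and 1 holds no other reducible group.

**Step 2**
Reactants: 2 3,5-dimethoxy-2-methylphenol
Product: 3 3,5-dimethoxy-2-methylphenyl N-isopropylcarbamate
Conditions: i-PrNCO, Et3N (cat.), CH2Cl2, rt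
Reagents that add atoms: isopropyl isocyanate, CC(C)N=C=O
Why: Amine-catalysed addition of the phenol to the isocyanate (carbamoylation) gives a secondary carbamate, preferred to a diethylcarbamate because it can later be removed by a mild E1cB elimination that spares an aryl–silicon bond.

**Step 3**
Reactants: 3 3,5-dimethoxy-2-methylphenyl N-isopropylcarbamate
Product: 7 3,5-dimethoxy-2-methyl-6-(trimethylsilyl)phenyl N-isopropylcarbamate, via N-TBS carbamate 4 (not isolated), via C8a aryllithium 5 (not isolated), via N-TBS C8a-TMS carbamate 6 (not isolated)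
Conditions: TBSOTf, TMEDA, Et2O, 0 °C to rt; n-BuLi, TMEDA, −78 °C; TMSCl, −78 °C to rt; cold sat. aq NaHSO4 (brief)
Reagents that add atoms: TMSCl, C[Si](C)(C)Cl; TBSOTf, CC(C)(C)[Si](C)(C)OS(=O)(=O)C(F)(F)F (its silyl group is carried only by 4, 5, 6); n-BuLi, [Li]CCCC (its lithium is carried only by 5)
Why: Directed ortho metalation: transient N-silylation masks the N–H, the carbamate (the strongest oxygen-based directing group) and the future C8 methoxy group then cooperate to steer n-BuLi/TMEDA to the proton between them (future C8a) in preference to the C7 proton between the two methoxy groups and to the benzylic protons of the methyl group, TMSCl traps the aryllithium at −78 °C before an anionic Fries shift can start, and the brief acidic wash strips only the N-silyl group.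

**Step 4**
Reactants: 7 3,5-dimethoxy-2-methyl-6-(trimethylsilyl)phenyl N-isopropylcarbamate
Product: 9 3,5-dimethoxy-2-methyl-6-(trimethylsilyl)phenyl trifluoromethanesulfonate, via free o-silylphenol 8 (not isolated)
Conditions: DBU, Et2NH, MeCN, 40 °C; then PhNTf2, rt to 40 °C
Reagents that add atoms: N-phenylbis(trifluoromethanesulfonimide), O=S(=O)(N(c1ccccc1)S(=O)(=O)C(F)(F)F)C(F)(F)F
Why: DBU triggers E1cB loss of isopropyl isocyanate from the carbamate anion, Et2NH removes the isocyanate as a urea, and the hindered phenoxide is O-sulfonylated in the same flask by PhNTf2, so the aryl–silicon bond of this electron-rich ring never meets a proton source strong enough for protodesilylation.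

**Step 5**
Reactants: 10 methylmalonic acid
Product: 11 diallyl 2-methylmalonate
Conditions: allyl alcohol (excess), TsOH·H2O (cat.), cyclohexane, reflux, Dean–Stark
Reagents that add atoms: allyl alcohol, C=CCO
Why: Fischer esterification with azeotropic removal of water gives the C-methylated malonate free of its unmethylated and dimethylated relatives, which C-methylation of diallyl malonate would leave behind and of which the unmethylated one would outcompete 11 for the aryne.

**Step 6**
Reactants: 9 3,5-dimethoxy-2-methyl-6-(trimethylsilyl)phenyl trifluoromethanesulfonate; 11 diallyl 2-methylmalonate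
Product: 16 allyl 2-[1-(allyloxy)-1-oxopropan-2-yl]-4,6-dimethoxy-3-methylbenzoate (racemic at C4), via ring A aryne 12 (not isolated), via C8a aryl anion 13 (not isolated), via benzocyclobutenoxide 14 (not isolated), via C4 ester enolate 15 (not isolated)
Conditions: CsF (3 equiv), 11 (2 equiv), dry MeCN, 80 °C, 9 added slowly
Reagents that add atoms: none
Why: Fluoride attacks silicon in 9, triflate leaves and aryne 12 is released; its C4a–C8a triple bond is distorted by the sigma-withdrawing C8 methoxy group so that C4a is the more electrophilic end, and the fluoride-generated anion of 11 therefore bonds through carbon to C4a (C4–C4a) and leaves the charge on C8a beside oxygen (13). The malonate carbon of 13 is quaternary and offers no internal proton, so the aryl anion adds to one of the two equivalent ester carbonyls (4-exo-trig) to give 14, whose strained ring fragments at the C4–C1 bond, placing the ester on C8a (C8a–C1) and leaving enolate 15, which is protonated by fresh 11 and so carries the chain. The closest known reaction type is the fluoride-induced acyl-alkylation of arynes, the formal insertion of an aryne into the C–C sigma bond of malonates and beta-keto esters. No ring of the target closes, since the four-membered ring is only transient. C4 arises by protonation of an achiral enolate with no controlling element and is racemic, its configuration being set in step 10. The step needs regioselectivity (carbon to C4a, acyl to C8a) and acyl transfer ahead of external protonation; the first rests on the inductive pull of the C8 methoxy group outweighing the bulk of the C5 methyl group and the weak opposite bias of the remote C6 methoxy group, the second on dry CsF/MeCN and a low stationary concentration of 12.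

**Step 7**
Reactants: 16 allyl 2-[1-(allyloxy)-1-oxopropan-2-yl]-4,6-dimethoxy-3-methylbenzoate
Product: 17 allyl 2-[1-(allyloxy)-1-oxopropan-2-yl]-6-hydroxy-4-methoxy-3-methylbenzoate (racemic)
Conditions: BCl3 (1 M in CH2Cl2, 1.2 equiv), CH2Cl2, −78 to 0 °C; then H2O
Reagents that add atoms: none
Why: Chelation-directed aryl methyl ether cleavage: BCl3 is held in a six-membered chelate between the C1 ester carbonyl and the C8 methoxy oxygen, so chloride removes that methyl group only, the C6 methoxy group and both allyl esters being left at low temperature, and the Lewis acid is used now because the later lactol would dehydrate to an isocoumarin under such conditions.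

**Step 8**
Reactants: 17 allyl 2-[1-(allyloxy)-1-oxopropan-2-yl]-6-hydroxy-4-methoxy-3-methylbenzoate
Product: 18 allyl 2-[1-(allyloxy)-1-oxopropan-2-yl]-6-(benzyloxy)-4-methoxy-3-methylbenzoate (racemic)
Conditions: BnBr, K2CO3, acetone, reflux
Reagents that add atoms: benzyl bromide, BrCc1ccccc1
Why: Williamson ether synthesis on the hydrogen-bonded C8 phenol installs a group that shields it from acid chloride, ketene, diazomethane and carbenoid chemistry and that leaves at the end by the same hydrogenolysis as the ring B ethers, while K2CO3 is too weak to alkylate C4.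

**Step 9**
Reactants: 18 allyl 2-[1-(allyloxy)-1-oxopropan-2-yl]-6-(benzyloxy)-4-methoxy-3-methylbenzoate
Product: 19 rac-2-{2-[(allyloxy)carbonyl]-3-(benzyloxy)-5-methoxy-6-methylphenyl}propanoic acid
Conditions: LiOH·H2O (2 equiv), THF/H2O, rt; then 1 M HCl
Reagents that add atoms: lithium hydroxide, [Li+].[OH-]
Why: Sterically differentiated saponification (BAc2), as in the half-hydrolysis of homophthalate diesters: hydroxide reaches the aliphatic ester carbonyl, whereas the benzoate carbonyl is flanked by the C8 benzyloxy group and the C4a side chain and does not form the tetrahedral intermediate at room temperature.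

**Step 10**
Reactants: 19 rac-2-{2-[(allyloxy)carbonyl]-3-(benzyloxy)-5-methoxy-6-methylphenyl}propanoic acid; 20 (S)-pantolactone
Product: 23 (3S)-4,4-dimethyl-2-oxooxolan-3-yl (2S)-2-{2-[(allyloxy)carbonyl]-3-(benzyloxy)-5-methoxy-6-methylphenyl}propanoate, via racemic acid chloride 21 (not isolated), via aryl methyl ketene 22 (not isolated)
Conditions: (COCl)2, DMF (cat.), CH2Cl2, 0 °C to rt, evaporate; Me2NEt (3 equiv), toluene, 0 °C to rt; 20, −78 °C
Reagents that add atoms: oxalyl chloride, O=C(Cl)C(=O)Cl (its chlorine is carried only by 21)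
Why: Deracemisation through a ketene: dehydrochlorination of 21 erases C4, and amine-mediated addition of the alpha-hydroxy lactone to aryl methyl ketene 22 gives an enol whose protonation at C4 is directed by the pantolactone stereocentre, the established sense for 2-arylpropanoic acids being like to like ((R)-pantolactone gives (R)-esters), so the (S)-alcohol is used to set (4S).

**Step 11**
Reactants: 23 (3S)-4,4-dimethyl-2-oxooxolan-3-yl (2S)-2-{2-[(allyloxy)carbonyl]-3-(benzyloxy)-5-methoxy-6-methylphenyl}propanoate
Product: 25 (2S)-2-{2-[(allyloxy)carbonyl]-3-(benzyloxy)-5-methoxy-6-methylphenyl}propanoic acid, via peroxy acid 24 (not isolated)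
Conditions: LiOH, 30% H2O2, THF/H2O, 0 °C; Na2SO3; then cold 1 M HCl
Reagents that add atoms: hydrogen peroxide, OO
Why: Hydroperoxide-mediated ester cleavage uses a nucleophile that is more reactive and much less basic than hydroxide, so the activated ester of the alpha-hydroxy lactone is cut at 0 °C without enolising C4 (whose acidity is already lowered because the di-ortho-substituted ring cannot lie coplanar with an enolate) and without touching the shielded allyl benzoate.

**Step 12**
Reactants: 25 (2S)-2-{2-[(allyloxy)carbonyl]-3-(benzyloxy)-5-methoxy-6-methylphenyl}propanoic acid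
Product: 27 allyl 6-(benzyloxy)-2-[(2S)-4-diazo-3-oxobutan-2-yl]-4-methoxy-3-methylbenzoate, via (S)-acid chloride 26 (not isolated)
Conditions: (COCl)2, DMF (cat.), CH2Cl2, 0 °C, evaporate cold; CH2N2 (excess), Et2O, 0 °C
Reagents that add atoms: diazomethane, C=[N+]=[N-]; oxalyl chloride, O=C(Cl)C(=O)Cl (its chlorine is carried only by 26)
Why: Acylation of diazomethane by the acid chloride (first stage of the Arndt–Eistert sequence) forms the C3–CH2 bond, and because no amine base is present, excess diazomethane consumes the HCl and 2-arylpropanoyl chlorides hold their configuration under such conditions, (4S) should be kept.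

**Step 13**
Reactants: 28 methyl 2,4-dihydroxy-3,6-dimethylbenzoate
Product: 29 methyl 5-formyl-2,4-dihydroxy-3,6-dimethylbenzoate
Conditions: Cl2CHOMe, TiCl4, CH2Cl2, 0 °C to rt; then aq HCl
Reagents that add atoms: dichloromethyl methyl ether, COC(Cl)Cl (formyl carbon); water, O (formyl oxygen)
Why: Rieche formylation of a titanium-bound resorcinol attacks the only free ring position (ring B C5, ortho to C4–OH and para to C2–OH), so regiochemistry is not in question.

**Step 14**
Reactants: 29 methyl 5-formyl-2,4-dihydroxy-3,6-dimethylbenzoate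
Product: 30 methyl 2,4-dihydroxy-3,5,6-trimethylbenzoate
Conditions: H2 (3 bar), 10% Pd/C, AcOH, rt
Reagents that add atoms: none
Why: Catalytic hydrogenolysis of an o-hydroxyaryl aldehyde to the methylarene works as in step 1, and the methyl ester and the phenols are inert to it.

**Step 15**
Reactants: 30 methyl 2,4-dihydroxy-3,5,6-trimethylbenzoate
Product: 31 methyl 2,4-bis(benzyloxy)-3,5,6-trimethylbenzoate
Conditions: BnBr (3 equiv), K2CO3, DMF, 60 °C
Reagents that add atoms: benzyl bromide, BrCc1ccccc1
Why: Double Williamson ether synthesis, warmed so that the chelated and flanked C2–OH also reacts, keeps the phenols out of the O–H insertion of step 17 and stabilises the later acid against decarboxylation.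

**Step 16**
Reactants: 31 methyl 2,4-bis(benzyloxy)-3,5,6-trimethylbenzoate
Product: 32 2,4-bis(benzyloxy)-3,5,6-trimethylbenzoic acid
Conditions: KOH, DMSO/H2O, 100 °C; then 1 M HCl
Reagents that add atoms: potassium hydroxide, [K+].[OH-]
Why: Hydrolysis of a di-ortho-substituted methyl benzoate needs poorly solvated hydroxide in hot aqueous DMSO (attack at the acyl carbon or at the methyl carbon both end in the carboxylate), and aryl benzyl ethers are inert to these conditions.

**Step 17**
Reactants: 27 allyl 6-(benzyloxy)-2-[(2S)-4-diazo-3-oxobutan-2-yl]-4-methoxy-3-methylbenzoate; 32 2,4-bis(benzyloxy)-3,5,6-trimethylbenzoic acid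
Product: 33 allyl 6-(benzyloxy)-2-[(2S)-4-{[2,4-bis(benzyloxy)-3,5,6-trimethylbenzoyl]oxy}-3-oxobutan-2-yl]-4-methoxy-3-methylbenzoate
Conditions: Rh2(OAc)4 (1 mol %), CH2Cl2, rt, 27 added slowly to 32 (1.5 equiv)
Reagents that add atoms: none
Why: Carbenoid O–H insertion of an alpha-diazoketone into a carboxylic acid: the electrophilic rhodium carbenoid is captured by the acid O–H faster than by the allyl alkene or the ethers, the bulk of 32 does not matter because the new bond forms at the carboxyl oxygen, and the neutral medium at room temperature leaves C4 untouched.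

**Step 18**
Reactants: 33 allyl 6-(benzyloxy)-2-[(2S)-4-{[2,4-bis(benzyloxy)-3,5,6-trimethylbenzoyl]oxy}-3-oxobutan-2-yl]-4-methoxy-3-methylbenzoate
Product: 35 [(3R,4S)-8-(benzyloxy)-3-hydroxy-6-methoxy-4,5-dimethyl-1-oxo-3,4-dihydro-1H-isochromen-3-yl]methyl 2,4-bis(benzyloxy)-3,5,6-trimethylbenzoate, via open keto acid 34 (not isolated)
Conditions: Pd(PPh3)4 (5 mol %), N-methylaniline (2 equiv), THF, rt
Reagents that add atoms: none
Why: Tsuji–Trost-type deallylation, in which zerovalent palladium ionises the ester at its unhindered allyl end and the weakly basic aniline takes up the allyl group, frees the shielded C1 acid, which adds to the inductively activated C3 ketone (6-exo-trig) to close the lactol ring, C3 settling under thermodynamic control from C4 as (3R) with axial OH anti to the pseudoaxial C4 methyl group.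

**Step 19**
Reactants: 35 [(3R,4S)-8-(benzyloxy)-3-hydroxy-6-methoxy-4,5-dimethyl-1-oxo-3,4-dihydro-1H-isochromen-3-yl]methyl 2,4-bis(benzyloxy)-3,5,6-trimethylbenzoate
Product: 36 [(3R,4S)-3,8-dihydroxy-6-methoxy-4,5-dimethyl-1-oxo-3,4-dihydro-1H-isochromen-3-yl]methyl 2,4-dihydroxy-3,5,6-trimethylbenzoate (target)
Conditions: H2 (1 atm), 10% Pd/C, EtOAc, rt
Reagents that add atoms: none
Why: Neutral hydrogenolysis removes the three aryl benzyl ethers while the C3–O and CH2–O bonds, which are not benzylic, stay, the absence of acid avoids dehydration to the isocoumarin, the freed C8–OH hydrogen-bonds to C1=O and favours the closed form, C4 is untouched and C3 remains at its equilibrium (3R) configuration.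

**Compound list**
1 | 2-hydroxy-4,6-dimethoxybenzaldehyde | COc1cc(O)c(C=O)c(OC)c1 | starting material
2 | 3,5-dimethoxy-2-methylphenol | COc1cc(O)c(C)c(OC)c1 | intermediate
3 | 3,5-dimethoxy-2-methylphenyl N-isopropylcarbamate | COc1cc(OC(=O)NC(C)C)c(C)c(OC)c1 | intermediate
4 | 3,5-dimethoxy-2-methylphenyl N-(tert-butyldimethylsilyl)-N-isopropylcarbamate | COc1cc(OC(=O)N(C(C)C)[Si](C)(C)C(C)(C)C)c(C)c(OC)c1 | intermediate (not isolated)
5 | 6-lithio derivative of 4 (lithium on future C8a) | COc1cc(OC)c([Li])c(OC(=O)N(C(C)C)[Si](C)(C)C(C)(C)C)c1C | intermediate (not isolated)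
6 | 3,5-dimethoxy-2-methyl-6-(trimethylsilyl)phenyl N-(tert-butyldimethylsilyl)-N-isopropylcarbamate | COc1cc(OC)c([Si](C)(C)C)c(OC(=O)N(C(C)C)[Si](C)(C)C(C)(C)C)c1C | intermediate (not isolated)
7 | 3,5-dimethoxy-2-methyl-6-(trimethylsilyl)phenyl N-isopropylcarbamate | COc1cc(OC)c([Si](C)(C)C)c(OC(=O)NC(C)C)c1C | intermediate
8 | 3,5-dimethoxy-2-methyl-6-(trimethylsilyl)phenol | COc1cc(OC)c([Si](C)(C)C)c(O)c1C | intermediate (not isolated)
9 | 3,5-dimethoxy-2-methyl-6-(trimethylsilyl)phenyl trifluoromethanesulfonate | COc1cc(OC)c([Si](C)(C)C)c(OS(=O)(=O)C(F)(F)F)c1C | intermediate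
10 | methylmalonic acid | CC(C(=O)O)C(=O)O | starting material
11 | diallyl 2-methylmalonate | C=CCOC(=O)C(C)C(=O)OCC=C | intermediate
12 | 1,2-didehydro-3,5-dimethoxy-6-methylbenzene (ring A aryne, C4a–C8a) | COC1=CC(OC)=C(C)C#C1 | intermediate (not isolated)
13 | aryl anion at C8a carrying the bis(allyloxycarbonyl)ethyl group on C4a | COc1cc(OC)[c-]c(c1C)C(C)(C(=O)OCC=C)C(=O)OCC=C | intermediate (not isolated)
14 | benzocyclobutenoxide (four-membered ring C4a, C4, C1, C8a) | COc1cc(OC)c2c(c1C)C(C)(C(=O)OCC=C)C2([O-])OCC=C | intermediate (not isolated)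
15 | C4 ester enolate of 16 | COc1cc(OC)c(C(=O)OCC=C)c(c1C)C(C)=C([O-])OCC=C | intermediate (not isolated)
16 | allyl 2-[1-(allyloxy)-1-oxopropan-2-yl]-4,6-dimethoxy-3-methylbenzoate (racemic) | COc1cc(OC)c(C(=O)OCC=C)c(C(C)C(=O)OCC=C)c1C | intermediate
17 | allyl 2-[1-(allyloxy)-1-oxopropan-2-yl]-6-hydroxy-4-methoxy-3-methylbenzoate (racemic) | COc1cc(O)c(C(=O)OCC=C)c(C(C)C(=O)OCC=C)c1C | intermediate
18 | allyl 2-[1-(allyloxy)-1-oxopropan-2-yl]-6-(benzyloxy)-4-methoxy-3-methylbenzoate (racemic) | COc1cc(OCc2ccccc2)c(C(=O)OCC=C)c(C(C)C(=O)OCC=C)c1C | intermediate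
19 | rac-2-{2-[(allyloxy)carbonyl]-3-(benzyloxy)-5-methoxy-6-methylphenyl}propanoic acid | COc1cc(OCc2ccccc2)c(C(=O)OCC=C)c(C(C)C(=O)O)c1C | intermediate
20 | (S)-pantolactone | CC1(C)COC(=O)[C@H]1O | starting material
21 | rac-2-arylpropanoyl chloride from 19 | COc1cc(OCc2ccccc2)c(C(=O)OCC=C)c(C(C)C(=O)Cl)c1C | intermediate (not isolated)
22 | allyl 6-(benzyloxy)-4-methoxy-3-methyl-2-(1-oxoprop-1-en-2-yl)benzoate (aryl methyl ketene) | COc1cc(OCc2ccccc2)c(C(=O)OCC=C)c(C(C)=C=O)c1C | intermediate (not isolated)
23 | (3S)-4,4-dimethyl-2-oxooxolan-3-yl (2S)-2-{2-[(allyloxy)carbonyl]-3-(benzyloxy)-5-methoxy-6-methylphenyl}propanoate | COc1cc(OCc2ccccc2)c(C(=O)OCC=C)c([C@H](C)C(=O)O[C@@H]2C(=O)OCC2(C)C)c1C | intermediate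
24 | (2S)-2-{2-[(allyloxy)carbonyl]-3-(benzyloxy)-5-methoxy-6-methylphenyl}propaneperoxoic acid | COc1cc(OCc2ccccc2)c(C(=O)OCC=C)c([C@H](C)C(=O)OO)c1C | intermediate (not isolated)
25 | (2S)-2-{2-[(allyloxy)carbonyl]-3-(benzyloxy)-5-methoxy-6-methylphenyl}propanoic acid | COc1cc(OCc2ccccc2)c(C(=O)OCC=C)c([C@H](C)C(=O)O)c1C | intermediate
26 | (2S)-2-arylpropanoyl chloride from 25 | COc1cc(OCc2ccccc2)c(C(=O)OCC=C)c([C@H](C)C(=O)Cl)c1C | intermediate (not isolated)
27 | allyl 6-(benzyloxy)-2-[(2S)-4-diazo-3-oxobutan-2-yl]-4-methoxy-3-methylbenzoate | COc1cc(OCc2ccccc2)c(C(=O)OCC=C)c([C@H](C)C(=O)C=[N+]=[N-])c1C | intermediate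
28 | methyl 2,4-dihydroxy-3,6-dimethylbenzoate | COC(=O)c1c(C)cc(O)c(C)c1O | starting material
29 | methyl 5-formyl-2,4-dihydroxy-3,6-dimethylbenzoate | COC(=O)c1c(C)c(C=O)c(O)c(C)c1O | intermediate
30 | methyl 2,4-dihydroxy-3,5,6-trimethylbenzoate | COC(=O)c1c(C)c(C)c(O)c(C)c1O | intermediate
31 | methyl 2,4-bis(benzyloxy)-3,5,6-trimethylbenzoate | COC(=O)c1c(C)c(C)c(OCc2ccccc2)c(C)c1OCc1ccccc1 | intermediate
32 | 2,4-bis(benzyloxy)-3,5,6-trimethylbenzoic acid | OC(=O)c1c(C)c(C)c(OCc2ccccc2)c(C)c1OCc1ccccc1 | intermediate
33 | allyl 6-(benzyloxy)-2-[(2S)-4-{[2,4-bis(benzyloxy)-3,5,6-trimethylbenzoyl]oxy}-3-oxobutan-2-yl]-4-methoxy-3-methylbenzoate | COc1cc(OCc2ccccc2)c(C(=O)OCC=C)c([C@H](C)C(=O)COC(=O)c2c(C)c(C)c(OCc3ccccc3)c(C)c2OCc2ccccc2)c1C | intermediate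
34 | 6-(benzyloxy)-2-[(2S)-4-{[2,4-bis(benzyloxy)-3,5,6-trimethylbenzoyl]oxy}-3-oxobutan-2-yl]-4-methoxy-3-methylbenzoic acid | COc1cc(OCc2ccccc2)c(C(=O)O)c([C@H](C)C(=O)COC(=O)c2c(C)c(C)c(OCc3ccccc3)c(C)c2OCc2ccccc2)c1C | intermediate (not isolated)
35 | [(3R,4S)-8-(benzyloxy)-3-hydroxy-6-methoxy-4,5-dimethyl-1-oxo-3,4-dihydro-1H-isochromen-3-yl]methyl 2,4-bis(benzyloxy)-3,5,6-trimethylbenzoate | COc1cc(OCc2ccccc2)c2c(c1C)[C@H](C)[C@](O)(COC(=O)c1c(C)c(C)c(OCc3ccccc3)c(C)c1OCc1ccccc1)OC2=O | intermediate
36 | [(3R,4S)-3,8-dihydroxy-6-methoxy-4,5-dimethyl-1-oxo-3,4-dihydro-1H-isochromen-3-yl]methyl 2,4-dihydroxy-3,5,6-trimethylbenzoate | COc1cc(O)c2c(c1C)[C@H](C)[C@](O)(COC(=O)c1c(C)c(C)c(O)c(C)c1O)OC2=O | target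

**Step count**
Total step count: 19. Longest linear sequence: 14 steps (steps 1–4, 6–12 and 17–19, counted from 1). Side branches: step 5 (one step) and steps 13–16 (four steps).

**Steps most likely to fail**

Step 6. Three things could go wrong:
- The tertiary malonate anion may capture the aryne too slowly beside the C5 methyl group.
- Part of the addition may leak to C8a.
- The aryl anion may pick up an external proton before the acyl group has moved.

The fallback takes the methyl group out of the insertion. It sets out from 9, which is treated under the same fluoride conditions with commercial diallyl malonate, the less hindered and better precedented partner. This gives allyl 2-[2-(allyloxy)-2-oxoethyl]-4,6-dimethoxy-3-methylbenzoate F1. F1 is then methylated once at its benzylic ester position (LiHMDS, THF, −78 °C, then MeI), where a second methylation is held back by the di-ortho-substituted ring. The sequence comes back to the route at 16.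

Step 10. Two things could go wrong:
- The di-ortho-substituted ring is twisted out of the ketene plane, so control of the enol geometry and of the face of protonation at C4 may be weak.
- The acid chloride may close onto the neighbouring allyl ester before the ketene forms.

The fallback replaces asymmetric induction by classical resolution. It sets out from 19, which is combined with 1-phenylethylamine (as a single enantiomer, whichever gives the less soluble salt with the wanted acid). Fractional crystallisation gives 1-phenylethylammonium (2S)-2-{2-[(allyloxy)carbonyl]-3-(benzyloxy)-5-methoxy-6-methylphenyl}propanoate F2. Acidification of F2 comes back to the route at 25 and bypasses 23 and step 11. The mother liquors hold (2R)-2-{2-[(allyloxy)carbonyl]-3-(benzyloxy)-5-methoxy-6-methylphenyl}propanoic acid F3, which is returned to 19 by passage through 21 and 22 and hydration.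

Step 17. The rhodium carbenoid may be diverted before the acid traps it, by Wolff rearrangement, capture of adventitious water, attack of the neighbouring ester carbonyl or dimerisation. The fallback drops carbenoid chemistry for substitution. It sets out from 27, which is protonated with HBr (48% aq, Et2O/THF, −10 °C) to give allyl 6-(benzyloxy)-2-[(2S)-4-bromo-3-oxobutan-2-yl]-4-methoxy-3-methylbenzoate F4. The unhindered CH2Br carbon of F4 is then displaced by the carboxylate of 32 (KF, DMF, rt). This is the usual way to acyloxymethyl ketones of 2,6-disubstituted benzoic acids, and it is mild enough for a stereocentre alpha to the ketone. The sequence comes back to the route at 33.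

**Further compounds**
F1 | step 6 | allyl 2-[2-(allyloxy)-2-oxoethyl]-4,6-dimethoxy-3-methylbenzoate | COc1cc(OC)c(C(=O)OCC=C)c(CC(=O)OCC=C)c1C
F2 | step 10 | 1-phenylethylammonium (2S)-2-{2-[(allyloxy)carbonyl]-3-(benzyloxy)-5-methoxy-6-methylphenyl}propanoate (hand of the amine not drawn) | COc1cc(OCc2ccccc2)c(C(=O)OCC=C)c([C@H](C)C(=O)[O-])c1C.CC([NH3+])c1ccccc1
F3 | step 10 | (2R)-2-{2-[(allyloxy)carbonyl]-3-(benzyloxy)-5-methoxy-6-methylphenyl}propanoic acid | COc1cc(OCc2ccccc2)c(C(=O)OCC=C)c([C@@H](C)C(=O)O)c1C
F4 | step 17 | allyl 6-(benzyloxy)-2-[(2S)-4-bromo-3-oxobutan-2-yl]-4-methoxy-3-methylbenzoate | COc1cc(OCc2ccccc2)c(C(=O)OCC=C)c([C@H](C)C(=O)CBr)c1C
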